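**Retrosynthetic overview**
1. Target 18 is a C2-symmetric 2,6-diaryl-3,7-dioxabicyclo[3.3.0]octane-1,5-diol (C1/C5 carbinol bridgeheads, C2/C6 benzylic, O3/O7, C4/C8 methylene). Both aryl–C bonds are cut last, back to bis-lactone 8 (C2/C6 as lactone carbonyls) and diarylzinc 15, one molecule of which carries both aryl groups.
2. The bis-lactone core comes from the butane-2,3-diacetal of dimethyl L-tartrate (2) and two formaldehyde units. In one flask, ring A is made by an aldol bond C4–C5 and a lactone bond O3–C2, and ring B by C8–C1 and O7–C6: a twofold formal (3+2) annulation of formaldehyde.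
3. Enabling feature: the chain C2–C1(OH)–C5(OH)–C6 is a tartaric acid skeleton. At the diester level both bridgehead carbons are enolisable CH groups, and each ring O–CH2 unit is one formaldehyde spanning an enolate carbon and the ester carbon 1,3 to it; the C2 axis lets both rings form by the same event.
4. Ring order: temporary dioxane ring (step 1), then lactone rings A and B together (step 2), then removal of the dioxane and conversion of both C=O into CH–Ar (steps 3–5 and 10), then desilylation (step 11).
5. Absolute configuration comes from L-tartrate (both carbinol carbons inverted by equatorial enolate attack); the benzylic centres come from convex-face arylation.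

Key step: step 2

Assumption: enolates of diacetal 2 are taken to react on their equatorial face, anti to the syn-axial methoxy group, as expected for exocyclic enolates on such a chair. Formaldehyde is used as the anhydrous monomer.

**Step 1**
Reactants: 1 dimethyl L-tartrate
Product: 2 dimethyl (2R,3R,5R,6R)-5,6-dimethoxy-5,6-dimethyl-1,4-dioxane-2,3-dicarboxylate
Conditions: 2,2,3,3-tetramethoxybutane, camphorsulfonic acid (cat.), MeOH, reflux
Reagents that add atoms: 2,2,3,3-tetramethoxybutane COC(C)(OC)C(C)(OC)OC
Why: Acid-catalysed transacetalisation of the trans-diol with the bis(dimethyl ketal) of butanedione (butane-2,3-diacetal protection) under thermodynamic control should place both OMe groups axial (anomeric effect) and both esters equatorial, so the two acetal centres (R,R) follow from the tartrate centres.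

**Step 2**
Reactants: 2 dimethyl (2R,3R,5R,6R)-5,6-dimethoxy-5,6-dimethyl-1,4-dioxane-2,3-dicarboxylate, 3 formaldehyde
Product: 6 butane-2,3-diacetal of (1S,5S)-1,5-dihydroxy-3,7-dioxabicyclo[3.3.0]octane-2,6-dione, via mono(hydroxymethyl) diester lithium alkoxide 4 (not isolated), via bis(hydroxymethyl) diester dilithium alkoxide 5 (not isolated)
Conditions: LiN(i-Pr)2 (1.1 equiv), THF, −78 °C; CH2O (1.1 equiv, THF solution), −78 °C; LiN(i-Pr)2 (1.2 equiv), −78 °C; CH2O (1.2 equiv), −78 °C; then −78 → 0 °C; AcOH
Reagents that add atoms: none
Why: Deprotonation of 2 gives the exocyclic ester enolate, which adds to formaldehyde (aldol) to form the CH2–C(bridgehead) bond, and the sequence is repeated at the second carbinol carbon in the same flask at −78 °C; on warming, each lithium alkoxide attacks the ester on the neighbouring ring carbon and expels methoxide, forming the O–C(=O) bond that later becomes the benzylic O–C bond. The closest known reaction type is the aldol–lactonisation that gives paraconic esters from succinate enolates (first stage of the Stobbe condensation), which cannot go on to elimination here because the aldol carbon is quaternary, together with the known alkylation and aldol chemistry of tartrate acetal enolates. Each γ-lactone ring (rings A and B) closes by 5-exo-trig acyl substitution of an equatorial CH2O– group on the axial ester of the neighbouring carbon, a gauche pair. Both new quaternary stereocentres are set by equatorial attack on the enolate, anti to the syn-axial OMe group of the diacetal chair, which pushes the ester axial and inverts each carbinol carbon relative to L-tartrate (R to S at the diester stage). The step needs freedom from β-elimination of the ring oxygen, which the acetal ring should secure at −78 °C by holding that C–O bond near the nodal plane of the enolate; it needs both aldol additions to be complete before any lactonisation, which holding −78 °C until the second addition is over should secure; and it needs the same facial sense at both carbons, which the C2-symmetric template enforces and ring closure filters, since a mixed axial/equatorial adduct cannot lactonise twice.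

**Step 3**
Reactants: 6 butane-2,3-diacetal of (1S,5S)-1,5-dihydroxy-3,7-dioxabicyclo[3.3.0]octane-2,6-dione
Product: 7 (1S,5S)-1,5-dihydroxy-3,7-dioxabicyclo[3.3.0]octane-2,6-dione
Conditions: CF3CO2H/H2O (9:1), rt; evaporation
Reagents that add atoms: none
Why: Acid hydrolysis of the bis-ketal (standard removal of a butane-2,3-diacetal) should release the tertiary cis-diol while the γ-lactones and the two quaternary stereocentres, which carry no acidic hydrogen, stay untouched.

**Step 4**
Reactants: 7 (1S,5S)-1,5-dihydroxy-3,7-dioxabicyclo[3.3.0]octane-2,6-dione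
Product: 8 (1S,5S)-1,5-bis(trimethylsilyloxy)-3,7-dioxabicyclo[3.3.0]octane-2,6-dione
Conditions: MeC(OSiMe3)=NSiMe3 (1.5 equiv), MeCN, 50 °C; evaporation
Reagents that add atoms: N,O-bis(trimethylsilyl)acetamide CC(=N[Si](C)(C)C)O[Si](C)(C)C
Why: Silylation of the hindered tertiary hydroxyls with a strong neutral silyl donor, both silyl groups of which are transferable, should give small, non-participating ethers that tolerate hydride reduction, bromosilane and organozinc reagents and do not block the convex face; the by-product acetamide is too weak a nucleophile to open the lactones.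

**Step 5**
Reactants: 8 (1S,5S)-1,5-bis(trimethylsilyloxy)-3,7-dioxabicyclo[3.3.0]octane-2,6-dione
Product: 10 (1S,5S)-1,5-bis(trimethylsilyloxy)-3,7-dioxabicyclo[3.3.0]octane-2,6-diyl diacetate (anomeric mixture), via aluminium bis-lactolate 9 (not isolated)
Conditions: i-Bu2AlH (2.2 equiv), CH2Cl2, −78 °C; then pyridine, 4-(dimethylamino)pyridine, Ac2O, −78 → 0 °C; aq. KNaC4H4O6
Reagents that add atoms: acetic anhydride CC(=O)OC(C)=O
Why: Reductive acetylation of lactones (Rychnovsky protocol) relies on the tetrahedral aluminium lactolate being stable at −78 °C and acylated in situ, so neither ring should open; the two acetal centres form as a mixture, which is removed in step 10.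

**Step 6**
Reactants: 11 4-bromo-2-methoxyphenol
Product: 12 (4-bromo-2-methoxyphenoxy)(tert-butyl)dimethylsilane
Conditions: TBSCl, imidazole, DMF, rt
Reagents that add atoms: tert-butyldimethylsilyl chloride CC(C)(C)[Si](C)(C)Cl
Why: Standard silylation of a phenol gives an aryl silyl ether that tolerates magnesium insertion and transmetalation and is removed by fluoride together with the other silyl groups.

**Step 7**
Reactants: 12 (4-bromo-2-methoxyphenoxy)(tert-butyl)dimethylsilane
Product: 13 [4-(tert-butyldimethylsilyloxy)-3-methoxyphenyl]magnesium bromide (titrated THF stock solution)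
Conditions: Mg turnings, I2 (cat.), THF, 40 °C
Reagents that add atoms: magnesium [Mg]
Why: Insertion of magnesium into the aryl C–Br bond (Grignard formation) is routine for silyl-protected bromophenols; the stock solution is titrated and drawn on in steps 8 and 9.

**Step 8**
Reactants: 13 [4-(tert-butyldimethylsilyloxy)-3-methoxyphenyl]magnesium bromide
Product: 14 bromo[4-(tert-butyldimethylsilyloxy)-3-methoxyphenyl]zinc (THF solution)
Conditions: ZnBr2 (1.0 equiv, fused), THF, 0 °C
Reagents that add atoms: zinc dibromide Br[Zn]Br
Why: Transmetalation of an aryl Grignard reagent onto zinc dibromide is fast and should give the arylzinc bromide cleanly, with magnesium dibromide staying in solution.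

**Step 9**
Reactants: 14 bromo[4-(tert-butyldimethylsilyloxy)-3-methoxyphenyl]zinc, 13 [4-(tert-butyldimethylsilyloxy)-3-methoxyphenyl]magnesium bromide
Product: 15 bis[4-(tert-butyldimethylsilyloxy)-3-methoxyphenyl]zinc (THF solution)
Conditions: 13 (1.0 equiv, from the same stock solution) added to 14, THF, 0 °C → rt
Reagents that add atoms: none
Why: A second transmetalation of the Grignard reagent onto the arylzinc bromide should give the diarylzinc, a single reagent molecule holding the two aryl groups that the bis-electrophile of step 10 needs, and a milder, less basic aryl donor than the Grignard reagent itself.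

**Step 10**
Reactants: 10 (1S,5S)-1,5-bis(trimethylsilyloxy)-3,7-dioxabicyclo[3.3.0]octane-2,6-diyl diacetate, 15 bis[4-(tert-butyldimethylsilyloxy)-3-methoxyphenyl]zinc
Product: 17 (1R,2S,5R,6S)-2,6-bis[4-(tert-butyldimethylsilyloxy)-3-methoxyphenyl]-1,5-bis(trimethylsilyloxy)-3,7-dioxabicyclo[3.3.0]octane, via bis(α-bromo ether) 16 (not isolated)
Conditions: 10, Me3SiBr, CH2Cl2, 0 °C, then evaporation; 15 (1.2 equiv, THF solution), toluene, −40 °C → rt; aq. NH4Cl
Reagents that add atoms: none
Why: C-arylation of an α-bromo ether by an arylzinc reagent through the cyclic oxocarbenium ion (the uncatalysed C-glycosylation of glycosyl bromides with diarylzinc reagents is the model) should transfer both aryl groups of 15, since the arylzinc bromide left after the first transfer still arylates the second oxocarbenium ion with help from the zinc and magnesium dibromides present; no elimination is possible because the neighbouring bridgehead is quaternary, and each aryl group should arrive on the convex face of the cis-fused bicycle, cis to the adjacent bridgehead silyloxy group as the inside-attack model for 2-alkoxy five-ring oxocarbenium ions also predicts, setting both benzylic centres S (aryl exo).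

**Step 11**
Reactants: 17 (1R,2S,5R,6S)-2,6-bis[4-(tert-butyldimethylsilyloxy)-3-methoxyphenyl]-1,5-bis(trimethylsilyloxy)-3,7-dioxabicyclo[3.3.0]octane
Product: 18 (1R,2S,5R,6S)-2,6-bis(4-hydroxy-3-methoxyphenyl)-3,7-dioxabicyclo[3.3.0]octane-1,5-diol
Conditions: Bu4NF, AcOH, THF, 0 °C → rt
Reagents that add atoms: none
Why: Fluoride-mediated desilylation should cleave the two aryl and two tertiary silyl ethers, with AcOH buffering to keep the phenoxide from opening the benzylic ethers through a quinone methide, so all four stereocentres are retained.

**Compound list**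
1 | dimethyl L-tartrate, dimethyl (2R,3R)-2,3-dihydroxybutanedioate | COC(=O)[C@H](O)[C@@H](O)C(=O)OC | starting material
2 | dimethyl (2R,3R,5R,6R)-5,6-dimethoxy-5,6-dimethyl-1,4-dioxane-2,3-dicarboxylate (esters equatorial, OMe axial) | COC(=O)[C@@H]1O[C@@](C)(OC)[C@](C)(OC)O[C@H]1C(=O)OC | intermediate
3 | formaldehyde (monomer, from cracked paraformaldehyde) | C=O | starting material
4 | dimethyl (2S,3R,5R,6R)-2-(hydroxymethyl)-5,6-dimethoxy-5,6-dimethyl-1,4-dioxane-2,3-dicarboxylate (as lithium alkoxide; CH2O equatorial, its ester axial) | COC(=O)[C@@]1(CO)O[C@@](C)(OC)[C@](C)(OC)O[C@H]1C(=O)OC | intermediate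
5 | dimethyl (2S,3S,5R,6R)-2,3-bis(hydroxymethyl)-5,6-dimethoxy-5,6-dimethyl-1,4-dioxane-2,3-dicarboxylate (as dilithium alkoxide; both CH2O equatorial, both esters axial) | COC(=O)[C@@]1(CO)O[C@@](C)(OC)[C@](C)(OC)O[C@]1(CO)C(=O)OC | intermediate
6 | butane-2,3-diacetal (acetal carbons R,R) of (1S,5S)-1,5-dihydroxy-3,7-dioxabicyclo[3.3.0]octane-2,6-dione, a [4.3.3]propellane bis-lactone | O=C1OC[C@@]2(O[C@@](C)(OC)[C@](C)(OC)O3)C(=O)OC[C@@]123 | intermediate
7 | (1S,5S)-1,5-dihydroxy-3,7-dioxabicyclo[3.3.0]octane-2,6-dione | O=C1OC[C@@]2(O)C(=O)OC[C@@]12O | intermediate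
8 | (1S,5S)-1,5-bis(trimethylsilyloxy)-3,7-dioxabicyclo[3.3.0]octane-2,6-dione | O=C1OC[C@@]2(O[Si](C)(C)C)C(=O)OC[C@@]12O[Si](C)(C)C | intermediate
9 | (1S,5S)-1,5-bis(trimethylsilyloxy)-3,7-dioxabicyclo[3.3.0]octane-2,6-diol (bis-lactol, formed as its bis(diisobutylaluminium) alkoxide; lactol carbons as a mixture) | OC1OC[C@@]2(O[Si](C)(C)C)C(O)OC[C@@]12O[Si](C)(C)C | intermediate
10 | (1S,5S)-1,5-bis(trimethylsilyloxy)-3,7-dioxabicyclo[3.3.0]octane-2,6-diyl diacetate (anomeric mixture) | CC(=O)OC1OC[C@@]2(O[Si](C)(C)C)C(OC(C)=O)OC[C@@]12O[Si](C)(C)C | intermediate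
11 | 4-bromo-2-methoxyphenol | COc1cc(Br)ccc1O | starting material
12 | (4-bromo-2-methoxyphenoxy)(tert-butyl)dimethylsilane | COc1cc(Br)ccc1O[Si](C)(C)C(C)(C)C | intermediate
13 | [4-(tert-butyldimethylsilyloxy)-3-methoxyphenyl]magnesium bromide | COc1cc([Mg]Br)ccc1O[Si](C)(C)C(C)(C)C | intermediate
14 | bromo[4-(tert-butyldimethylsilyloxy)-3-methoxyphenyl]zinc | COc1cc([Zn]Br)ccc1O[Si](C)(C)C(C)(C)C | intermediate
15 | bis[4-(tert-butyldimethylsilyloxy)-3-methoxyphenyl]zinc | COc1cc([Zn]c2ccc(O[Si](C)(C)C(C)(C)C)c(OC)c2)ccc1O[Si](C)(C)C(C)(C)C | intermediate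
16 | (1S,5S)-2,6-dibromo-1,5-bis(trimethylsilyloxy)-3,7-dioxabicyclo[3.3.0]octane (anomeric mixture) | BrC1OC[C@@]2(O[Si](C)(C)C)C(Br)OC[C@@]12O[Si](C)(C)C | intermediate
17 | (1R,2S,5R,6S)-2,6-bis[4-(tert-butyldimethylsilyloxy)-3-methoxyphenyl]-1,5-bis(trimethylsilyloxy)-3,7-dioxabicyclo[3.3.0]octane (aryl groups exo, cis to the bridgehead oxygens) | COc1cc([C@@H]2OC[C@@]3(O[Si](C)(C)C)[C@H](c4ccc(O[Si](C)(C)C(C)(C)C)c(OC)c4)OC[C@@]23O[Si](C)(C)C)ccc1O[Si](C)(C)C(C)(C)C | intermediate
18 | (1R,2S,5R,6S)-2,6-bis(4-hydroxy-3-methoxyphenyl)-3,7-dioxabicyclo[3.3.0]octane-1,5-diol | COc1cc([C@@H]2OC[C@@]3(O)[C@H](c4ccc(O)c(OC)c4)OC[C@@]23O)ccc1O | target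

**Totals**
Total step count: 11. Longest linear sequence: 7 (steps 1, 2, 3, 4, 5, 10, 11); the aryl branch (steps 6, 7, 8, 9) joins at step 10.

**Steps most likely to fail**

Step 2. The second enolisation may lose out to β-elimination of the ring oxygen or to retro-aldol of the first adduct. The first alkoxide may lactonise too early onto the still equatorial ester, which would block the second ring. Formaldehyde may oligomerise on the alkoxide, and the second attack may erode in facial selectivity. Fallback, setting out from 2: the two carbons are introduced by enolate alkylation instead of aldol, so that no free alkoxide exists until both are in place. Two separate alkylations with benzyl chloromethyl ether (LiN(i-Pr)2, THF, −78 °C) should give the mono(benzyloxymethyl) diester F1 and then the bis(benzyloxymethyl) diester F2. Hydrogenolysis (H2, Pd/C, EtOAc) would give the bis(hydroxymethyl) diester 5, now isolated as the free diol, and camphorsulfonic acid in toluene should lactonise it twice to come back to the route at 6.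

Step 10. Facial selectivity in the aryl transfer to the oxocarbenium ions may be poor, the second aryl group of the zinc reagent may transfer sluggishly so that the second substitution stalls, or the trimethylsilyl ethers may be lost to adventitious HBr. Fallback, setting out from 8: the benzylic centres are set by thermodynamically controlled ring closure instead of kinetic arylation. Reduction with i-Bu2AlH and aqueous work-up gives the free bis-lactol 9. Excess Grignard reagent 13 adds to its hydroxy-aldehyde form to give the 1,4-diaryl tetraol F3. Camphorsulfonic acid (cat.) with 4 Å molecular sieves in CH2Cl2 at 0 °C should ionise the electron-rich benzylic alcohols and let the primary hydroxyls close both tetrahydrofuran rings with the aryl groups exo, coming back to the route at 17.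

Step 5. Over-reduction to the ring-opened diol, migration of a silyl group to the aluminium lactolate, or incomplete double acetylation may occur. Fallback, setting out from 8: the oxocarbenium precursor is changed to a sulfone. The bis-lactol 9 is isolated after i-Bu2AlH reduction and treated with benzenesulfinic acid and CaCl2 in CH2Cl2 to give the bis(phenylsulfonyl) ether F4. Reaction of F4 with diarylzinc 15 and ZnBr2 in THF should give the diaryl compound directly, coming back to the route at 17 and bypassing 10 and 16.

**Further compounds**
F1 | step 2 | dimethyl (2S,3R,5R,6R)-2-[(benzyloxy)methyl]-5,6-dimethoxy-5,6-dimethyl-1,4-dioxane-2,3-dicarboxylate | COC(=O)[C@@]1(COCc2ccccc2)O[C@@](C)(OC)[C@](C)(OC)O[C@H]1C(=O)OC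
F2 | step 2 | dimethyl (2S,3S,5R,6R)-2,3-bis[(benzyloxy)methyl]-5,6-dimethoxy-5,6-dimethyl-1,4-dioxane-2,3-dicarboxylate | COC(=O)[C@@]1(COCc2ccccc2)O[C@@](C)(OC)[C@](C)(OC)O[C@]1(COCc2ccccc2)C(=O)OC
F3 | step 10 | (2R,3R)-1,4-bis[4-(tert-butyldimethylsilyloxy)-3-methoxyphenyl]-2,3-bis(hydroxymethyl)-2,3-bis(trimethylsilyloxy)butane-1,4-diol (benzylic carbinols as a mixture) | OC[C@@](O[Si](C)(C)C)(C(O)c1ccc(O[Si](C)(C)C(C)(C)C)c(OC)c1)[C@@](CO)(C(O)c1ccc(O[Si](C)(C)C(C)(C)C)c(OC)c1)O[Si](C)(C)C
F4 | step 5 | (1S,5S)-2,6-bis(phenylsulfonyl)-1,5-bis(trimethylsilyloxy)-3,7-dioxabicyclo[3.3.0]octane (anomeric mixture) | O=S(=O)(c1ccccc1)C1OC[C@@]2(O[Si](C)(C)C)C(S(=O)(=O)c3ccccc3)OC[C@@]12O[Si](C)(C)C
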